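**Retrosynthetic overview**
1. Target ⇒ chemoselective MnO2 oxidation of an allylic triol ⇒ B-alkyl Suzuki union at C12–C13 of a C16 ring fragment (vinyl group on C9) with a C14 epoxy vinyl iodide made from nerol.
2. Ring fragment ⇒ one-flask cationic cascade on an A/B trans-decalin: 10→9 methyl shift, 5→10 hydride shift, then Grob cleavage of C3–C4. This passes through the same C5 cation and makes the same ring-A opening proposed for the oxidosqualene → iridal/marneral pathway.
3. Decalin ⇒ epoxide-initiated cation–olefin bicyclisation of a (10S,11S)-epoxyfarnesyl sulfone, reached from farnesol by SeO2 oxidation and Sharpless epoxidation.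
4. Order of ring events: initiator oxirane → ring A → ring B → ring A cleaved, so ring B is the cyclohexane of the target. The side-chain oxirane is made separately by Sharpless epoxidation.

Assumption: the side-chain oxirane is taken exactly as written in the SMILES, i.e. cis (nerol-type), CH = R and C(CH3) = S. Atom labels follow triterpene numbering: C3 carbinol/aldehyde carbon, C4 bears C24H3 and C23H2O, C5/C10 ring fusion, C8 carbinol carbon, C9 quaternary carbon, C11/C12 first side-chain carbons.

**Step 1**
Reactants: 1 (2E,6E)-farnesol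
Product: 3 (2E,6E)-farnesyl phenyl sulfone, via farnesyl bromide 2 (not isolated)
Conditions: PBr3 (0.4 equiv), Et2O, 0 °C; then PhSO2Na (1.5 equiv), DMF, 23 °C
Reagents that add atoms: sodium benzenesulfinate [Na+].[O-]S(=O)c1ccccc1
Why: Bromination of the allylic alcohol and SN2 S-alkylation of the sulfinate proceed without allylic transposition, so both E olefins are kept, and the sulfone survives all later acidic and oxidising steps before it becomes the vinyl handle.

**Step 2**
Reactants: 3 (2E,6E)-farnesyl phenyl sulfone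
Product: 4 (2E,6E,10E)-12-hydroxyfarnesyl phenyl sulfone
Conditions: SeO2 (0.2 equiv), t-BuOOH (3 equiv), salicylic acid (0.1 equiv), CH2Cl2, 0 to 23 °C
Reagents that add atoms: tert-butyl hydroperoxide CC(C)(C)OO
Why: Riley allylic oxidation (ene reaction, then 2,3-sigmatropic shift) attacks the most electron-rich terminal olefin and gives the E-hydroxymethyl group selectively, which puts oxygen on the carbon that becomes the aldehyde.

**Step 3**
Reactants: 4 (2E,6E,10E)-12-hydroxyfarnesyl phenyl sulfone
Product: 5 (10S,11S)-10,11-epoxy-12-hydroxyfarnesyl phenyl sulfone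
Conditions: Ti(OiPr)4 (10 mol %), L-(+)-diethyl tartrate (12 mol %), t-BuOOH (2 equiv), 4 Å MS, CH2Cl2, −20 °C
Reagents that add atoms: tert-butyl hydroperoxide CC(C)(C)OO
Why: Sharpless asymmetric epoxidation touches only the allylic-alcohol olefin and with L-(+)-tartrate gives the S,S oxirane (same facial sense as geraniol to its 2S,3S epoxide), which is the only stereochemical input for the whole carbocycle.

**Step 4**
Reactants: 5 (10S,11S)-10,11-epoxy-12-hydroxyfarnesyl phenyl sulfone
Product: 6 12-O-TBDPS ether of 5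
Conditions: TBDPSCl (1.1 equiv), imidazole (2 equiv), DMF, 23 °C
Reagents that add atoms: tert-butylchlorodiphenylsilane CC(C)(C)[Si](Cl)(c1ccccc1)c1ccccc1
Why: Standard silylation gives an acid-robust ether that, unlike an ester, cannot participate at the oxirane carbon during cyclisation.

**Step 5**
Reactants: 6 12-O-TBDPS ether of 5
Product: 8 3β-hydroxy-23-(TBDPS-oxy)drim-8-en-11-yl phenyl sulfone, via drim-7-ene isomer 7 (not isolated)
Conditions: HNTf2 (5 mol %), CH2Cl2–(CF3)2CHOH 4:1, −40 °C, then 23 °C
Reagents that add atoms: none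
Why: This is an epoxide-initiated cation–olefin bicyclisation (the laboratory counterpart of the oxidosqualene cyclase reaction) in which the protonated oxirane opens at its tertiary carbon with inversion, the E,E-triene folds chair–chair so that antiparallel additions give the trans-decalin with 3β-OH, equatorial 4α-CH2OSi (trans to the chain in the E olefin), 5α-H and 10β-CH3, and on warming the same acid equilibrates kinetic olefin 7 through the C8 cation to the tetrasubstituted olefin while the sulfone resists ionisation.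

**Step 6**
Reactants: 8 3β-hydroxy-23-(TBDPS-oxy)drim-8-en-11-yl phenyl sulfone
Product: 11 monocyclic diol sulfone (ring B core), via iodane adduct 9 (not isolated), via seco-aldehyde trifluoroacetate 10 (not isolated)
Conditions: PhI(OCOCF3)2 (1.05 equiv), CH2Cl2–(CF3)2CHOH 4:1, −40 to −10 °C; then MeOH, NaBH4 (5 equiv), −40 to 23 °C
Reagents that add atoms: [bis(trifluoroacetoxy)iodo]benzene O=C(OI(OC(=O)C(F)(F)F)c1ccccc1)C(F)(F)F
Why: Proposed new method: trivalent iodine adds to the less hindered α face of the tetrasubstituted olefin and trifluoroacetate opens the iodonium ion diaxially at C8 from the β face (as water does at C6 of a steroidal 5-ene), which sets 8β-O/8α-CH3 and leaves an axial 9α-iodanyl hypernucleofuge antiperiplanar to the 10β-methyl; loss of PhI then drives the 10→9 methyl shift (sets C9, Westphalen type, with the weakly donating and weakly participating trifluoroacetate in the role of the 6β-acetate and the rigid trans-decalin forbidding ring contraction), the 5α→10α hydride shift (sets C10), and, from the same C5 cation invoked for the cyclase, Grob fragmentation of C3–C4 pushed by the free 3-OH, in which the relaxed ring A half-chair holds C24 in the nodal plane and the oxygen-deactivated C23 axial so that CH2OSi ends cis to C10; the closest known reaction types are iodane-mediated oxidative 1,2-shifts of alkenes, Westphalen/backbone rearrangements and cationic Grob (retro-Prins) fragmentation, and borohydride in methanol finally reduces the aldehyde and methanolyses the tertiary trifluoroacetate.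

**Step 7**
Reactants: 11 monocyclic diol sulfone
Product: 13 vinyl triol, via silylmethyl sulfone 12 (not isolated)
Conditions: n-BuLi (3.2 equiv), THF–DMPU, −78 °C; Me3SiCH2I (1.3 equiv), −78 to 0 °C; then Bu4NF (5 equiv), THF, 65 °C
Reagents that add atoms: (iodomethyl)trimethylsilane C[Si](C)(C)CI
Why: In this Kocienski-type sulfone methylenation the α-sulfonyl carbanion (the two alkoxides are carried along) is C-alkylated, fluoride then triggers β-silyl sulfone elimination to the terminal olefin (C11=C12) and removes the TBDPS group in the same operation, and no stereocentre is touched.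

**Step 8**
Reactants: 14 nerol
Product: 15 (2R,3S)-2,3-epoxynerol
Conditions: Ti(OiPr)4 (10 mol %), D-(−)-diethyl tartrate (12 mol %), t-BuOOH (2 equiv), 4 Å MS, CH2Cl2, −20 °C
Reagents that add atoms: tert-butyl hydroperoxide CC(C)(C)OO
Why: Sharpless asymmetric epoxidation oxidises only the allylic olefin, the Z geometry of nerol gives the cis oxirane required by the target, and D-(−)-tartrate gives the 2R,3S enantiomer (L-(+)-tartrate gives 2S,3R).

**Step 9**
Reactants: 15 (2R,3S)-2,3-epoxynerol
Product: 17 terminal epoxy enyne, via epoxyneryl triflate 16 (not isolated)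
Conditions: Tf2O (1.1 equiv), 2,6-lutidine (1.3 equiv), CH2Cl2, −78 °C; then LiCH2C≡CLi (from propyne, n-BuLi 2 equiv, TMEDA), THF, −78 °C; H2O
Reagents that add atoms: propyne CC#C
Why: SN2 displacement of the primary triflate by the more reactive sp3 terminus of 1,3-dilithiopropyne at −78 °C is much faster than attack on the hindered trisubstituted oxirane, so both oxirane centres are kept.

**Step 10**
Reactants: 17 terminal epoxy enyne
Product: 18 (E)-2-methylalkenyl pinacol boronate
Conditions: CuCl (10 mol %), Xantphos (10 mol %), NaOt-Bu (1.5 equiv), B2pin2 (1.3 equiv), MeI (4 equiv), THF, 23 °C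
Reagents that add atoms: bis(pinacolato)diboron CC1(C)OB(OC1(C)C)B1OC(C)(C)C(C)(C)O1; iodomethane CI
Why: In this copper-catalysed carboboration a syn borylcupration places boron on the terminal carbon and the alkenylcopper is trapped by MeI, which fixes the trisubstituted olefin geometry (chain trans to boron) under conditions harmless to the oxirane.

**Step 11**
Reactants: 18 (E)-2-methylalkenyl pinacol boronate
Product: 19 (E)-epoxy vinyl iodide
Conditions: NaOMe (1.1 equiv), THF–MeOH, −78 °C; then ICl (1.0 equiv), −78 °C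
Reagents that add atoms: iodine monochloride ClI
Why: Iododeboronation of the preformed methoxide ate complex proceeds with retention of olefin geometry and is far faster than attack of the halogen on the prenyl olefin.

**Step 12**
Reactants: 13 vinyl triol; 19 (E)-epoxy vinyl iodide
Product: 21 epoxy triol (C30), via B-alkyl borane 20 (not isolated)
Conditions: 9-BBN (3.5 equiv), THF, 0 to 40 °C; then 19, Pd(dppf)Cl2 (5 mol %), AsPh3 (5 mol %), Cs2CO3 (3 equiv), DMF–H2O, 23 °C
Reagents that add atoms: none
Why: In this B-alkyl Suzuki–Miyaura coupling 9-BBN hydroborates only the monosubstituted olefin (the primary hydroxyls are carried as borinates that hydrolyse on work-up) and the sp3–sp2 coupling keeps the E geometry of the iodide and tolerates the oxirane.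

**Step 13**
Reactants: 21 epoxy triol (C30)
Product: 22 target CNP0179098.1
Conditions: MnO2 (activated, 20 equiv), CH2Cl2, 23 °C
Reagents that add atoms: none
Why: MnO2 oxidises only the allylic primary alcohol to the enal and leaves the saturated primary alcohol, the tertiary alcohol, the oxirane and the olefin geometry untouched.

**Compound list**
1 | (2E,6E)-farnesol | CC(C)=CCC/C(C)=C/CC/C(C)=C/CO | starting material
2 | (2E,6E)-farnesyl bromide | CC(C)=CCC/C(C)=C/CC/C(C)=C/CBr | intermediate
3 | (2E,6E)-farnesyl phenyl sulfone | CC(C)=CCC/C(C)=C/CC/C(C)=C/CS(=O)(=O)c1ccccc1 | intermediate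
4 | (2E,6E,10E)-12-hydroxyfarnesyl phenyl sulfone | OC/C(C)=C/CC/C(C)=C/CC/C(C)=C/CS(=O)(=O)c1ccccc1 | intermediate
5 | (2E,6E,10S,11S)-10,11-epoxy-12-hydroxyfarnesyl phenyl sulfone | O=S(=O)(c1ccccc1)C/C=C(C)/CC/C=C(C)/CC[C@@H]1O[C@@]1(C)CO | intermediate
6 | 12-O-TBDPS ether of 5 | O=S(=O)(c1ccccc1)C/C=C(C)/CC/C=C(C)/CC[C@@H]1O[C@@]1(C)CO[Si](c1ccccc1)(c1ccccc1)C(C)(C)C | intermediate
7 | trans-decalin, 7-ene isomer (3β-OH, 4α-CH2OTBDPS, 4β-CH3, 5α-H, 9α-H, 10β-CH3, 9β-CH2SO2Ph) | O[C@H]1CC[C@]2(C)[C@@H](CS(=O)(=O)c3ccccc3)C(C)=CC[C@H]2[C@]1(C)CO[Si](c1ccccc1)(c1ccccc1)C(C)(C)C | intermediate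
8 | trans-decalin, 8(9)-ene (3β-OH, 4α-CH2OTBDPS, 4β-CH3, 5α-H, 10β-CH3) | O[C@H]1CC[C@]2(C)C(CS(=O)(=O)c3ccccc3)=C(C)CC[C@H]2[C@]1(C)CO[Si](c1ccccc1)(c1ccccc1)C(C)(C)C | intermediate
9 | 8β-trifluoroacetoxy-8α-methyl-9α-[phenyl(trifluoroacetoxy)iodanyl] adduct of 8 | O[C@H]1CC[C@]2(C)[C@](CS(=O)(=O)c3ccccc3)(I(c3ccccc3)OC(=O)C(F)(F)F)[C@@](C)(OC(=O)C(F)(F)F)CC[C@H]2[C@]1(C)CO[Si](c1ccccc1)(c1ccccc1)C(C)(C)C | intermediate
10 | 3,4-seco aldehyde (8β-OCOCF3, 9β-CH3, 9α-CH2SO2Ph, 10α-H, CH2OTBDPS cis to C10) | O=S(=O)(c1ccccc1)C[C@@]1(C)[C@H](CCC=O)/C(=C(/C)CO[Si](c2ccccc2)(c2ccccc2)C(C)(C)C)CC[C@]1(C)OC(=O)C(F)(F)F | intermediate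
11 | diol sulfone (C3-OH, 8β-OH) | O=S(=O)(c1ccccc1)C[C@@]1(C)[C@H](CCCO)/C(=C(/C)CO[Si](c2ccccc2)(c2ccccc2)C(C)(C)C)CC[C@]1(C)O | intermediate
12 | C11-(trimethylsilylmethyl) sulfone (C11 epimers) | O=S(=O)(c1ccccc1)C(C[Si](C)(C)C)[C@@]1(C)[C@H](CCCO)/C(=C(/C)CO[Si](c2ccccc2)(c2ccccc2)C(C)(C)C)CC[C@]1(C)O | intermediate
13 | vinyl triol (ring fragment, C16) | C=C[C@@]1(C)[C@H](CCCO)/C(=C(/C)CO)CC[C@]1(C)O | intermediate
14 | nerol | CC(C)=CCC/C(C)=C\CO | starting material
15 | (2R,3S)-2,3-epoxynerol | CC(C)=CCC[C@]1(C)O[C@@H]1CO | intermediate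
16 | (2R,3S)-2,3-epoxyneryl triflate | CC(C)=CCC[C@]1(C)O[C@@H]1COS(=O)(=O)C(F)(F)F | intermediate
17 | cis-epoxy enyne (oxirane CH = R, C(CH3) = S) | CC(C)=CCC[C@]1(C)O[C@@H]1CCC#C | intermediate
18 | (E)-alkenyl pinacol boronate, oxirane as in 17 | CC(C)=CCC[C@]1(C)O[C@@H]1CC/C(C)=C/B1OC(C)(C)C(C)(C)O1 | intermediate
19 | (E)-vinyl iodide, oxirane as in 17 | CC(C)=CCC[C@]1(C)O[C@@H]1CC/C(C)=C/I | intermediate
20 | C12 B-alkyl-9-BBN of 13, primary hydroxyls as 9-BBN borinates | C1CCC2CCCC1B2CC[C@@]3(C)[C@H](CCCOB4C5CCCC4CCC5)/C(=C(/C)COB4C5CCCC4CCC5)CC[C@]3(C)O | intermediate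
21 | epoxy triol (allylic alcohol precursor of the target) | CC(C)=CCC[C@]1(C)O[C@@H]1CC/C(C)=C/CC[C@@]1(C)[C@H](CCCO)/C(=C(/C)CO)CC[C@]1(C)O | intermediate
22 | CNP0179098.1 | CC(C)=CCC[C@]1(C)O[C@@H]1CC/C(C)=C/CC[C@@]1(C)[C@H](CCCO)/C(=C(/C)C=O)CC[C@]1(C)O | target

**Step count**
Total steps: 13. Longest linear sequence: 9 (steps 1–7, 12, 13).

**Steps most likely to fail**

**Step 6 (iodane cascade).** The risks are acyloxonium participation, proton loss at C10 (a Westphalen-type olefin), or a methyl shift from C4.
Fallback from 8, rejoining at 10: replace the one-flask iodane oxidation with a halonium addition followed by a separate silver solvolysis.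
- NBS (1.05 equiv) and CF3CO2H (5 equiv) in CH2Cl2 at −40 °C give, by diaxial opening of the α-bromonium ion, the 9α-bromo-8β-trifluoroacetate F1.
- The C8/C9 stereochemistry can be proven on this bromide before any cation is made.
- AgSbF6 (1.2 equiv) with 2,6-di-tert-butylpyridine in CH2Cl2 at −78 to −20 °C then abstracts the axial bromide and releases the same methyl shift, hydride shift and Grob sequence to 10.
- Aldehyde 10 is reduced to 11 as in step 6.

**Step 5 (cationic bicyclisation and olefin equilibration).** The sulfone-deactivated terminal olefin may stop the reaction at the monocycle, or the strong acid may start a premature backbone rearrangement.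
Fallback from 6, rejoining at 8: switch from a cationic to a radical ring closure.
- Cp2TiCl2 (2.2 equiv) and Mn dust in THF at 23 °C generate Cp2TiCl (trivalent titanium).
- This opens the oxirane homolytically and two 6-endo closures, then β-hydride elimination, give the exocyclic-olefin decalin F2.
- F2 is isomerised under near-neutral conditions with RhCl3·3H2O (5 mol %) in EtOH at 80 °C to 8.

**Step 7 (alkylation of a neopentyl sulfonyl carbanion).** The risks are steric failure of the alkylation, or alkoxide-driven fragmentation with loss of sulfinate.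
Fallback from 11, rejoining at 13: use oxidative desulfonylation and olefination instead of alkylation and elimination.
- n-BuLi (3.2 equiv), then Me3SiOOSiMe3 in THF at −78 °C, converts the carbanion into the C11 aldehyde F3.
- Ph3P=CH2 in THF at 0 °C (not basic enough to deprotonate the tertiary alcohol, so no retro-aldol) gives the vinyl silyl ether F4.
- Bu4NF in THF at 23 °C gives 13.

**Further compounds**
F1 | step 6 | 9α-bromo-8β-trifluoroacetoxy-8α-methyl decalin | O[C@H]1CC[C@]2(C)[C@](CS(=O)(=O)c3ccccc3)(Br)[C@@](C)(OC(=O)C(F)(F)F)CC[C@H]2[C@]1(C)CO[Si](c1ccccc1)(c1ccccc1)C(C)(C)C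
F2 | step 5 | exocyclic 8-methylene decalin (9α-H) | O[C@H]1CC[C@]2(C)[C@@H](CS(=O)(=O)c3ccccc3)C(=C)CC[C@H]2[C@]1(C)CO[Si](c1ccccc1)(c1ccccc1)C(C)(C)C
F3 | step 7 | C11 aldehyde | O=C[C@@]1(C)[C@H](CCCO)/C(=C(/C)CO[Si](c2ccccc2)(c2ccccc2)C(C)(C)C)CC[C@]1(C)O
F4 | step 7 | vinyl diol TBDPS ether | C=C[C@@]1(C)[C@H](CCCO)/C(=C(/C)CO[Si](c2ccccc2)(c2ccccc2)C(C)(C)C)CC[C@]1(C)O
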